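A direct plan would carry all six bromines into the ether-forming step. The phenoxide of 2,3,5-tribromo-4-methoxyphenol (A1) would displace one bromide of bromanil (A2) by addition–elimination. The aryloxyquinone (A3) would be reduced to its hydroquinone (A4), and the methyl ether would be cleaved last. Its weakest steps would be:
- the preparation of A1, which would need a protecting-group relay on hydroquinone and a bromination meta to the free hydroxyl, and so would add length without complexity;
- the mono-substitution of A2, because A3 would still carry three displaceable bromides and a hindered, electron-poor phenoxide would add slowly, so that over-substitution would compete;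
- the final demethylation of A4, where the ortho-hydroxy/ortho′-bromo ether could close to a dibenzodioxin on any basic excursion.

**New strategy.** The route disconnects five C–Br bonds instead of the crowded ether. In the target, C3, C4 and C6 of ring B (the hydroquinone ring) and C3′ and C5′ of ring A (the 4-hydroxyphenoxy ring) all lie ortho to a free hydroxyl, whereas the lone C6′–H is meta to one. The ether is therefore made first, between unhindered partners, with only the non-innate C2′ bromine brought in by a commercial phenol. After the three hydroxyls are unmasked, one phenol-directed pentabromination writes the rest of the pattern. No bromoquinone, no mono-substitution of a tetrahalide, no protecting-group relay and no deprotection of a hexabromide remain.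

Key step: step 3

Remark: atom labels are not the locants of the systematic names. Ring B carries the ether oxygen at C1 and hydroxyls at C2 and C5; ring A carries the ether oxygen at C1′ and the hydroxyl at C4′. Compounds 1 and 2 are taken as catalogue compounds. The target is achiral, so no stereocentre has to be set.

Step 1
Reactants: 1 2-bromo-4-methoxyphenol (1.0 equiv); 2 (2,5-dimethoxyphenyl)boronic acid (2.0 equiv)
Product: 3 2-bromo-1-(2,5-dimethoxyphenoxy)-4-methoxybenzene
Conditions: Cu(OAc)2 (20 mol%), pyridine (5 equiv), 4 Å MS, CH2Cl2, O2 (1 atm), rt, 48 h
Reagents that add atoms: none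
Why: Chan–Lam–Evans oxidative O-arylation, in which the aryl group of 2 should transmetalate to a divalent copper phenoxide of 1 and C–O reductive elimination from trivalent copper should give the ether at room temperature, where the ring A C–Br bond is inert; each partner carries only one ortho substituent, so the coupling is far less hindered than any union of brominated rings.

Step 2
Reactants: 3 2-bromo-1-(2,5-dimethoxyphenoxy)-4-methoxybenzene
Product: 5 2-(2-bromo-4-hydroxyphenoxy)benzene-1,4-diol, via tris(dibromoboryl) aryl ether 4 (not isolated)
Conditions: BBr3 (4.5 equiv), CH2Cl2, –78 °C → rt, 12 h, N2; then H2O, 0 °C; extraction with degassed EtOAc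
Reagents that add atoms: none
Why: Lewis-acid O-demethylation (bromide attacks the methyl carbon of each BBr3-bound methoxy group, SN2), which should not touch the diaryl ether or the aryl bromide; hydrolysis of the aryl borates 4 frees the three phenols.

Step 3
Reactants: 5 2-(2-bromo-4-hydroxyphenoxy)benzene-1,4-diol
Product: 6 2,3,5-tribromo-6-(2,3,5-tribromo-4-hydroxyphenoxy)benzene-1,4-diol (target)
Conditions: Br2 (5.1 equiv, dropwise), glacial AcOH, N2, dark, 15 → 55 °C, 6 h; work-up: H2O, aq. Na2S2O4 wash, crystallisation, kept acidic
Reagents that add atoms: bromine, BrBr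
Why: Five successive electrophilic aromatic substitutions should take place, each through an arenium ion (or its bromocyclohexadienone tautomer) stabilised by the lone pair of an ortho hydroxyl. The closest known reactions are the exhaustive bromination of hydroquinone to tetrabromohydroquinone and of 4-alkoxyphenols to their 2,6-dibromides with Br2 in acetic acid. No ring is closed and no stereocentre is formed; the step only has to distinguish the six C–H positions of 5. C3, C4 and C6 of ring B and C3′ and C5′ of ring A are each ortho to a free hydroxyl (C4 and C6 are also para or ortho to the ether oxygen), whereas C6′ is meta to the ring A hydroxyl, is activated only by the twisted diaryl ether oxygen and ends on a ring that already carries three bromines, so the sixth substitution should be far slower than the five wanted ones and the bromine should be spent before it starts. Ring B that is oxidised by bromine to the quinone should re-enter by 1,4-addition of the HBr formed, and the dithionite wash should return any quinone that is left, so that all oxidation levels converge on 6. The anhydrous acidic medium should suppress ipso attack at C1′ and should keep the product away from base, under which the ortho-hydroxy/ortho′-bromo ether could cyclise.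

**Compound list**
1 | 2-bromo-4-methoxyphenol | COc1ccc(O)c(Br)c1 | starting material
2 | (2,5-dimethoxyphenyl)boronic acid | COc1ccc(OC)c(B(O)O)c1 | starting material
3 | 2-bromo-1-(2,5-dimethoxyphenoxy)-4-methoxybenzene | COc1ccc(Oc2cc(OC)ccc2OC)c(Br)c1 | intermediate
4 | tris(dibromoboryl) aryl ether: 2-bromo-4-(dibromoboranyloxy)-1-[2,5-bis(dibromoboranyloxy)phenoxy]benzene | BrB(Br)Oc1ccc(Oc2cc(OB(Br)Br)ccc2OB(Br)Br)c(Br)c1 | intermediate
5 | 2-(2-bromo-4-hydroxyphenoxy)benzene-1,4-diol | Oc1ccc(Oc2cc(O)ccc2O)c(Br)c1 | intermediate
6 | 2,3,5-tribromo-6-(2,3,5-tribromo-4-hydroxyphenoxy)benzene-1,4-diol (achiral) | Oc1c(Br)cc(Oc2c(O)c(Br)c(Br)c(O)c2Br)c(Br)c1Br | target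

Total step count: 3. Longest linear sequence: 3 steps (1 → 3 → 5 → 6; 2 enters in step 1).

Steps most likely to fail:

1. Step 3 (key step). What may go wrong: oxidation of ring B to the quinone level by bromine may outrun substitution at the last flanked positions (C3, C6, C3′), so that the mixture stalls on partly brominated hydroquinone/quinone pairs. Fallback, from 5 back to 6: the oxidation would be driven to completion on purpose. With Br2 (7 equiv) in AcOH, then 10 vol% H2O, 20 → 70 °C, bromination should finish at the quinone level by addition of Br2 or HBr and loss of HBr, the way hydroquinone is taken to bromanil. Ring A would still be brominated under control of its free hydroxyl. This should give one crystalline compound, 2,3,5-tribromo-6-(2,3,5-tribromo-4-hydroxyphenoxy)cyclohexa-2,5-diene-1,4-dione (F1). Reduction of F1 with Na2S2O4 (EtOAc/H2O, rt, N2) would then give 6.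

2. Step 1. What may go wrong: slow transmetalation and C–O reductive elimination between an ortho-bromophenol and an ortho-methoxy boronic acid, while protodeboronation and oxidative hydroxylation use up the boron partner. Fallback, from 2 back to 5: the roles of the rings would be exchanged and the ether made by SNAr at ring A. Oxidation of 2 (H2O2, aq. NaOH/THF, 0 °C) would give 2,5-dimethoxyphenol (F2). The second partner would be commercial 3-bromo-4-fluorobenzaldehyde (F3). F2 and F3 with K2CO3 in DMAc at 110 °C should give 3-bromo-4-(2,5-dimethoxyphenoxy)benzaldehyde (F4), because only the fluoride of F3 lies para to the formyl group and the bromide should stay in place. Baeyer–Villiger oxidation of F4 (mCPBA, CH2Cl2, rt) would give 3-bromo-4-(2,5-dimethoxyphenoxy)phenyl formate (F5). Methanolysis of F5 (K2CO3 cat., MeOH) would give 3-bromo-4-(2,5-dimethoxyphenoxy)phenol (F6). BBr3 under the conditions of step 2 would cleave the two methyl ethers of F6 to 5.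

3. Step 2. What may go wrong: incomplete cleavage of the methoxy group at C2, which is flanked by the aryloxy group, and air oxidation of the freed hydroquinone during isolation. Fallback, from 3 back to 5: ring B would be unmasked oxidatively. (NH4)2Ce(NO3)6 (2.2 equiv) in MeCN/H2O at 0 °C should convert the more electron-rich, 1,2,4-trioxygenated ring B of 3 into the quinone 2-(2-bromo-4-methoxyphenoxy)cyclohexa-2,5-diene-1,4-dione (F7), ring A being deactivated by its bromine. Reduction of F7 with Na2S2O4 (EtOAc/H2O, rt) would give 2-(2-bromo-4-methoxyphenoxy)benzene-1,4-diol (F8). The one remaining, unhindered methyl ether of F8 would be cleaved with BBr3 (3 equiv, CH2Cl2, –78 °C → rt) to 5, which would be carried crude into step 3.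

**Further compounds**
F1 | step 3 | 2,3,5-tribromo-6-(2,3,5-tribromo-4-hydroxyphenoxy)cyclohexa-2,5-diene-1,4-dione | O=C1C(Br)=C(Br)C(=O)C(Oc2cc(Br)c(O)c(Br)c2Br)=C1Br
F2 | step 1 | 2,5-dimethoxyphenol | COc1ccc(OC)c(O)c1
F3 | step 1 | 3-bromo-4-fluorobenzaldehyde | O=Cc1ccc(F)c(Br)c1
F4 | step 1 | 3-bromo-4-(2,5-dimethoxyphenoxy)benzaldehyde | COc1ccc(OC)c(Oc2ccc(C=O)cc2Br)c1
F5 | step 1 | 3-bromo-4-(2,5-dimethoxyphenoxy)phenyl formate | COc1ccc(OC)c(Oc2ccc(OC=O)cc2Br)c1
F6 | step 1 | 3-bromo-4-(2,5-dimethoxyphenoxy)phenol | COc1ccc(OC)c(Oc2ccc(O)cc2Br)c1
F7 | step 2 | 2-(2-bromo-4-methoxyphenoxy)cyclohexa-2,5-diene-1,4-dione | COc1ccc(OC2=CC(=O)C=CC2=O)c(Br)c1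
F8 | step 2 | 2-(2-bromo-4-methoxyphenoxy)benzene-1,4-diol | COc1ccc(Oc2cc(O)ccc2O)c(Br)c1
A1 | direct plan | 2,3,5-tribromo-4-methoxyphenol | COc1c(Br)cc(O)c(Br)c1Br
A2 | direct plan | bromanil (2,3,5,6-tetrabromocyclohexa-2,5-diene-1,4-dione) | O=C1C(Br)=C(Br)C(=O)C(Br)=C1Br
A3 | direct plan | 2,3,5-tribromo-6-(2,3,5-tribromo-4-methoxyphenoxy)cyclohexa-2,5-diene-1,4-dione | O=C1C(Br)=C(Br)C(=O)C(Oc2cc(Br)c(OC)c(Br)c2Br)=C1Br
A4 | direct plan | 2,3,5-tribromo-6-(2,3,5-tribromo-4-methoxyphenoxy)benzene-1,4-diol | Oc1c(Br)c(Br)c(O)c(Oc2cc(Br)c(OC)c(Br)c2Br)c1Br
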